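## Structural features

The target is a flavonol: benzene ring A is fused to a 4-pyranone ring C (a chromen-4-one), and a catechol-derived ring B is joined to C2 by a single aryl–vinyl bond. There is no stereocentre, so the problem is one of connectivity and of telling five oxygens apart: O3 on ring C, O5 and O7 on ring A, O3' and O4' on ring B. Four of them (3, 7, 3', 4') are hydrogen sulfate monoesters, while the 5-hydroxyl is free and locked in a six-membered hydrogen bond to the C4 carbonyl. The sulfate esters are the fragile part: they are strong acids, hydrolyse under acidic conditions (the enol-type 3-sulfate and the free-acid form most easily) and cannot be carried through ether cleavage or silica chromatography, so they must be installed last. The free catechol and the 3-hydroxy-4-pyranone of the penultimate polyphenol are air-sensitive in base. The real difficulties are two: building ring C with the correct oxygenation at C3 and on ring A in few steps, and sulfating four hydroxyls exhaustively while sparing the fifth. The second is eased by the structure itself, since the chelated 5-hydroxyl is by far the least nucleophilic. The first is answered by ring A: C8a (bearing O1) and C4a (bearing the C4 carbonyl) are adjacent, and C4a has the oxygenated C5 as its other neighbour, which is the pattern left when a 3-alkoxyaryne takes a nucleophile at the remote aryne carbon and an electrophile at the carbon beside the alkoxy group.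

## Logic of the disconnections

**17 to 16.** No skeletal bond is cut; the four sulfate O–H bonds are traded for sodium ion pairs. The cut is placed here because 17 is a strong tetraprotic acid that catalyses its own hydrolysis, whereas 16 can be purified and stored. The gain is that purification is separated from release of the acid. The demand is a proton-for-sodium exchange that is complete, cold and brief.

**16 to 14 (through 15).** The four S–O bonds at O3, O7, O3' and O4' are cut. They are cut together because no sulfate would survive the ether cleavage that precedes them. The gain is a simple, crystalline pentahydroxy compound. The demand is sulfation that is exhaustive at the catechol pair and at O3 but does not touch O5; this rests on the O5–H to C4 carbonyl hydrogen bond.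

**14 to 13.** Five O–alkyl bonds are cut: three O–CH2Ph (O3, O3', O4') and two O–CH3 (O5, O7). The ring-forming step needs every oxygen masked, because an aryne is protonated or O-arylated by any free hydroxyl. The gain is that 13 is neutral and chromatographable. The demand is one reagent that removes both kinds of ether, with benzyl cations intercepted so that ring A is not C-benzylated.

**13 to 7 and 11 (through 12).** O1–C8a and C4–C4a are cut, opening ring C. This is the most simplifying cut available: ring A becomes a derivative of a symmetrical phenol, and C2, C3, C4 with ring B become a linear keto ester that already carries O3. The forward step must meet four demands: oxygen must add to the aryne carbon remote from the C5 oxygen, the enolate must react at oxygen and not at carbon, the ester must sit cis to the new aryl ether oxygen, and the aryl anion must reach the ester before it finds a proton. For that reason the medium holds no acidic C–H solvent and 7 is fed slowly and in excess, because expelled methoxide consumes aryne.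

**11 to 8 and 9 (through 10).** The C–C bond between the ketone carbonyl carbon (future C2) and the benzyloxy-bearing carbon (future C3) is cut. This is a crossed Claisen retron; both halves are commercial and O3 arrives already protected. The demand is a non-enolisable, sufficiently reactive acyl donor (10) and enough enolate to absorb the acidity of the product.

**7 to 5 (through 6).** The triflate O–S bond and the carbamate O–C bond are cut. The carbamate has done its work as a director and is exchanged for the leaving group that the aryne needs. The gain is a stable, storable silyl carbamate. The demand is a carbamate cleavage that spares the aryl–silicon bond, which an N-monoalkyl carbamate meets by leaving through elimination.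

**5 to 2 (through 3 and 4).** The C2–Si bond is cut. Silicon is placed by metalation because the carbamate can direct it to the ring position that will become the aryne carbon beside a methoxy group. The gain is an unfunctionalised carbamate of a symmetrical phenol. The demand is metalation at the carbon between the carbamate and a methoxy group (C2 and C6 are equivalent) and not between the two methoxy groups.

**2 to 1.** The carbamate C–O bond is cut, leading back to a commercial symmetrical phenol. The demand is only a clean carbamoylation.

## Other disconnections considered

Alternative 1: biomimetic Claisen folding.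
- Cut: the ring A bond C4a–C5, which unravels ring A into the poly-β-carbonyl chain of methyl (Z)-8-(benzyloxy)-9-[3,4-bis(benzyloxy)phenyl]-3,5,7-trioxonon-8-enoate A1.
- Forward key step: methanolic KOH would drive chain carbon 6 of A1 onto the ester carbon; enolisation then aromatises ring A to the acylphloroglucinol (Z)-2-(benzyloxy)-3-[3,4-bis(benzyloxy)phenyl]-1-(2,4,6-trihydroxyphenyl)prop-2-en-1-one A2.
- In favour: the three ring A oxygens come from chain carbonyls and need no protecting groups, so on protecting-group count for ring A it is the better plan. Claisen-mode cyclisation of 3,5,7-triketo esters in strong base is an established reaction class, so on precedent for the key step it is also better.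
- Against: A1 must be built by acylating a polyanion with a cinnamoyl donor and is prone to aldol-mode folding (chain carbon 2 onto the C7 carbonyl), to pyranone lactonisation and to conjugate addition at its enone. After A2, ring C is still open. Closing it by oxa-Michael addition gives the flavanone oxidation level with two transient stereocentres, which a dehydrogenation must then erase.
- Comparison: this plan constructs the ring that can be bought and leaves the ring that cannot; the chosen plan does the opposite. Mechanistically it is safer at its key step but more fragile before and after it. In step count it should be clearly longer to reach 14.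

Alternative 2: C3 as an alkoxymethylene ylide.
- Cut: C3–C4 and the C2=C3 double bond.
- Forward key step: two equivalents of (benzyloxymethylene)triphenylphosphorane A4 would react with 2,4-bis(benzyloxy)-6-{[3,4-bis(benzyloxy)benzoyl]oxy}benzoyl chloride A3. C-acylation, proton transfer to the second equivalent of A4 and intramolecular Wittig olefination of the aryl ester carbonyl would give 3,5,7,3',4'-penta-O-benzylquercetin A5.
- In favour: every elementary step is of a known type, so the mechanistic risk is lower than that of the chosen key step. A5 carries only benzyl ethers, so 14 would follow by one neutral hydrogenolysis, which is milder than the Lewis-acid cleavage of the chosen plan. On both counts the alternative is the better.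
- Against: A3 needs a differentiated phloroglucinol carboxylic acid (two benzyl ethers, one aroyl ester, then the acid chloride), which costs several steps and risks acyl migration. A4 is an unstabilised α-alkoxy ylide whose phosphonium precursor comes from a carcinogenic chloromethyl ether, and half of it is spent as a base. A4 may also attack the aryl ester of A3, and the ketone-stabilised phosphorane is a sluggish partner for an ester carbonyl.
- Comparison: convergence is equal (two fragments). The ring A pattern is bought rather than generated. The chosen plan is shorter if its key step performs; the alternative is the more reliable.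

Alternative 3: thermal Mentzer fusion.
- Cut: C4–C4a and O1–C2.
- Forward key step: phloroglucinol A6 and methyl 3-(3,4-dimethoxyphenyl)-2-methoxy-3-oxopropanoate A7 would be heated together without solvent at about 250 °C. C-acylation of A6 by the ester of A7 and cyclodehydration onto its ketone would give 5,7-dihydroxy-3,3',4'-trimethoxyflavone A8, and BBr3 would then convert A8 into 14.
- In favour: the symmetry of A6 removes any regiochemical question, ring A needs no protection, and the reaction class is known for 3-methoxyflavones. A7 should be available by a single crossed Claisen condensation. Through A8, 14 would be reached in about three steps from commercial materials, against six in the chosen plan. On step economy and on precedent this alternative is plainly better.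
- Against: the conditions are brutal and are expected to give modest material balance with tar. Benzyl ethers cannot be used in A7, so all three ethers of A8 are methyl ethers, and the non-chelated 3-methyl ether of A8 is among the slower ones to cleave. The method is tied to phloroglucinol-type nucleophiles such as A6, which is no handicap for this ring A.
- Comparison: both plans close ring C onto an intact ring A. The chosen plan offers low temperature, a neutral chromatographable intermediate and regiocontrol that would carry over to unsymmetrical ring A patterns. For this target alone these advantages do not outweigh the brevity of the fusion; the chosen plan is preferred only where mild, general ring construction is valued above step count.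

Key step: step 5

Assumption: the target is taken as the fully protonated tetrakis(hydrogen sulfate) exactly as drawn. Such acids hydrolyse by self-catalysis, so the acid is released only in the last step, cold and dilute, and the tetrasodium salt 16 is the form to purify and store.

## Route

Step 1
Reactants: 1 3,5-dimethoxyphenol
Product: 2 3,5-dimethoxyphenyl N-isopropylcarbamate
Conditions: i-PrNCO (1.5 equiv), Et3N (0.2 equiv), CH2Cl2, rt
Reagents that add atoms: isopropyl isocyanate, CC(C)N=C=O
Why: Base-catalysed addition of a phenol to an isocyanate (carbamoylation); the N-monoalkyl carbamate is chosen because, once N-silylated, it is a strong director for ortho-metalation and can later be removed by mild elimination instead of hydrolysis.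

Step 2
Reactants: 2 3,5-dimethoxyphenyl N-isopropylcarbamate
Product: 5 3,5-dimethoxy-2-(trimethylsilyl)phenyl N-isopropylcarbamate, via N-TBS carbamate 3 (not isolated), via N-TBS 2-TMS carbamate 4 (not isolated)
Conditions: TBSOTf (1.05 equiv), TMEDA (1.1 equiv), Et2O, 0 °C to rt; then TMEDA (2 equiv), n-BuLi (2 equiv), −78 °C; TMSCl (3 equiv), −78 °C to rt; aq. NaHSO4
Reagents that add atoms: chlorotrimethylsilane, C[Si](C)(C)Cl
Why: Directed ortho-metalation: N-silylation by TBSOTf in the flask removes the acidic N–H and makes the carbamate a bulky, non-electrophilic director, lithiation then takes place at the carbon flanked by the carbamate and a methoxy group (C2 and C6 are equivalent), the aryllithium is silylated, and the labile N–Si bond is hydrolysed on acidic work-up.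

Step 3
Reactants: 5 3,5-dimethoxy-2-(trimethylsilyl)phenyl N-isopropylcarbamate
Product: 7 3,5-dimethoxy-2-(trimethylsilyl)phenyl trifluoromethanesulfonate, via ortho-silylphenol 6 (not isolated)
Conditions: DBU (1.5 equiv), Et2NH (1.2 equiv), MeCN, 40 °C; then PhNTf2 (1.5 equiv), rt
Reagents that add atoms: N-phenylbis(trifluoromethanesulfonimide), O=S(=O)(N(c1ccccc1)S(=O)(=O)C(F)(F)F)C(F)(F)F
Why: E1cB cleavage of the N–H carbamate (deprotonation at nitrogen, loss of phenoxide, capture of the isocyanate by diethylamine) followed by O-triflation of the phenoxide in the same flask; the medium is non-aqueous and only mildly basic, so the aryl–silicon bond should survive.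

Step 4
Reactants: 8 3,4-bis(benzyloxy)benzoic acid; 9 methyl benzyloxyacetate
Product: 11 methyl 2-(benzyloxy)-3-[3,4-bis(benzyloxy)phenyl]-3-oxopropanoate (racemic), via acyl imidazolide 10 (not isolated)
Conditions: 8, CDI (1.1 equiv), THF, rt to 40 °C; separately 9 (2.2 equiv), LiN(SiMe3)2 (2.2 equiv), THF, −78 °C; add the solution of 10, −78 to −20 °C; AcOH, then H2O
Reagents that add atoms: none
Why: Crossed Claisen condensation of a lithium ester enolate with a non-enolisable acyl imidazolide; two equivalents of enolate are used because the β-keto ester is more acidic than the starting ester and is deprotonated as it forms, which also shields it from a second acylation; the new stereocentre is enolisable, forms racemic and is erased in step 5.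

Step 5
Reactants: 7 3,5-dimethoxy-2-(trimethylsilyl)phenyl trifluoromethanesulfonate; 11 methyl 2-(benzyloxy)-3-[3,4-bis(benzyloxy)phenyl]-3-oxopropanoate
Product: 13 3,3',4'-tri-O-benzyl-5,7-di-O-methylquercetin, via 3,5-dimethoxybenzyne 12 (not isolated)
Conditions: 11 (1.0 equiv), CsF (4 equiv), THF, 65 °C; 7 (1.5 equiv) in THF added over 4 h
Reagents that add atoms: none
Why: Proposed new method: fluoride removes the trimethylsilyl group of 7 and triflate departs to give aryne 12, whose C3 methoxy group withdraws electrons inductively and distorts the triple bond, so a nucleophile should bond to the carbon that carried the triflate (future C8a) and leave the negative charge on the carbon beside the methoxy group (future C4a). The nucleophile wanted is the ketone-derived oxygen of the caesium enolate of 11, which forms O1–C8a; the aryl anion then adds to the ester carbonyl in a 6-exo-trig addition–elimination, methoxide leaves, and C4–C4a and ring C (a 4-pyranone) are complete. The closest known reaction types are the fluoride-induced annulation of arynes with salicylate esters to xanthones (aryl ether formation, then acyl substitution by the aryl anion) and the acyl-alkylation of arynes by β-keto esters, which is the competing C-arylation channel. No stereocentre is formed and the racemic centre of 11 disappears on enolisation. Three selectivities are needed: the aryne regiochemistry, fixed by the methoxy group at the future C5 while the second methoxy group simply lands on C7; oxygen over carbon attack, for which the substrate offers a fully substituted enolate carbon flanked by benzyloxy, aroyl and ester groups, a large caesium counter-ion and the early, charge-controlled transition state typical of arynes; and the enolate geometry, since only the chelated U-shaped enolate (E by the sequence rule, because the benzyloxy oxygen outranks the ester carbon) places the ester cis to the new aryl ether oxygen. THF is preferred to acetonitrile because the aryl anion must reach the ester before it meets a proton donor, and the slow feed of excess 7 allows for the aryne that expelled methoxide will consume.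

Step 6
Reactants: 13 3,3',4'-tri-O-benzyl-5,7-di-O-methylquercetin
Product: 14 quercetin (3,5,7,3',4'-pentahydroxyflavone)
Conditions: BBr3 (10 equiv), C6HMe5 (6 equiv), CH2Cl2, −78 °C to rt; MeOH, then H2O
Reagents that add atoms: none
Why: Lewis-acid cleavage of aryl alkyl ethers: the benzyl ethers ionise at low temperature and the benzyl cations are captured by pentamethylbenzene (Friedel–Crafts scavenging) before they can alkylate ring A; on warming, bromide dealkylates the boron-complexed methyl ethers, the chelated 5-methoxy first and the 7-methoxy last, and the flavonol core tolerates these conditions.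

Step 7
Reactants: 14 quercetin
Product: 16 tetrasodium quercetin 3,7,3',4'-tetrasulfate, via triethylammonium tetrasulfate 15 (not isolated)
Conditions: SO3·NMe3 (16 equiv), Et3N (16 equiv), DMF, 60 °C, Ar; then NaOAc, MeOH; gel filtration (Sephadex G-10, H2O)
Reagents that add atoms: sulfur trioxide–trimethylamine complex, C[N+](C)(C)S(=O)(=O)[O-]; sodium acetate, CC(=O)[O-].[Na+]
Why: O-Sulfation of phenolic and enolic hydroxyls by a sulfur trioxide–amine complex; excess reagent and moderate heat push the reaction at the hindered catechol pair and at O3, while the 5-hydroxyl, held in a hydrogen bond to the C4 carbonyl and not deprotonated by triethylamine, should remain free; exchange with sodium acetate gives a salt that precipitates and can be separated from partially sulfated material by gel filtration.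

Step 8
Reactants: 16 tetrasodium quercetin 3,7,3',4'-tetrasulfate
Product: 17 quercetin 3,7,3',4'-tetra-O-sulfate (free acid, the target)
Conditions: sulfonic acid resin (H+ form), H2O, 0–4 °C; freeze-dry at once
Reagents that add atoms: none
Why: Cation exchange of sodium for protons on a strongly acidic resin; the sulfate monoesters are fully ionised, so the exchange is complete, and cold, dilute, brief handling limits acid-catalysed loss of sulfate.

## Compound list

1 | 3,5-dimethoxyphenol | COc1cc(O)cc(OC)c1 | starting material
2 | 3,5-dimethoxyphenyl N-isopropylcarbamate | COc1cc(OC)cc(OC(=O)NC(C)C)c1 | intermediate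
3 | 3,5-dimethoxyphenyl N-(tert-butyldimethylsilyl)-N-isopropylcarbamate | COc1cc(OC)cc(OC(=O)N(C(C)C)[Si](C)(C)C(C)(C)C)c1 | intermediate (not isolated)
4 | 3,5-dimethoxy-2-(trimethylsilyl)phenyl N-(tert-butyldimethylsilyl)-N-isopropylcarbamate | COc1cc(OC)c([Si](C)(C)C)c(OC(=O)N(C(C)C)[Si](C)(C)C(C)(C)C)c1 | intermediate (not isolated)
5 | 3,5-dimethoxy-2-(trimethylsilyl)phenyl N-isopropylcarbamate | COc1cc(OC)c([Si](C)(C)C)c(OC(=O)NC(C)C)c1 | intermediate
6 | 3,5-dimethoxy-2-(trimethylsilyl)phenol | COc1cc(O)c([Si](C)(C)C)c(OC)c1 | intermediate (not isolated)
7 | 3,5-dimethoxy-2-(trimethylsilyl)phenyl trifluoromethanesulfonate | COc1cc(OC)c([Si](C)(C)C)c(OS(=O)(=O)C(F)(F)F)c1 | intermediate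
8 | 3,4-bis(benzyloxy)benzoic acid | O=C(O)c1ccc(OCc2ccccc2)c(OCc2ccccc2)c1 | starting material
9 | methyl benzyloxyacetate | COC(=O)COCc1ccccc1 | starting material
10 | [3,4-bis(benzyloxy)phenyl](1H-imidazol-1-yl)methanone | O=C(c1ccc(OCc2ccccc2)c(OCc2ccccc2)c1)n1ccnc1 | intermediate (not isolated)
11 | methyl 2-(benzyloxy)-3-[3,4-bis(benzyloxy)phenyl]-3-oxopropanoate (racemic, enolisable centre) | COC(=O)C(OCc1ccccc1)C(=O)c1ccc(OCc2ccccc2)c(OCc2ccccc2)c1 | intermediate
12 | 3,5-dimethoxybenzyne | COC1=CC(OC)=CC#C1 | intermediate (not isolated)
13 | 3,3',4'-tri-O-benzyl-5,7-di-O-methylquercetin, 3-(benzyloxy)-2-[3,4-bis(benzyloxy)phenyl]-5,7-dimethoxy-4H-chromen-4-one | COc1cc(OC)c2c(=O)c(OCc3ccccc3)c(-c3ccc(OCc4ccccc4)c(OCc4ccccc4)c3)oc2c1 | intermediate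
14 | quercetin, 2-(3,4-dihydroxyphenyl)-3,5,7-trihydroxy-4H-chromen-4-one | O=c1c(O)c(-c2ccc(O)c(O)c2)oc2cc(O)cc(O)c12 | intermediate
15 | tetrakis(triethylammonium) quercetin 3,7,3',4'-tetrasulfate | O=c1c(OS(=O)(=O)[O-])c(-c2ccc(OS(=O)(=O)[O-])c(OS(=O)(=O)[O-])c2)oc2cc(OS(=O)(=O)[O-])cc(O)c12.CC[NH+](CC)CC.CC[NH+](CC)CC.CC[NH+](CC)CC.CC[NH+](CC)CC | intermediate (not isolated)
16 | tetrasodium quercetin 3,7,3',4'-tetrasulfate | O=c1c(OS(=O)(=O)[O-])c(-c2ccc(OS(=O)(=O)[O-])c(OS(=O)(=O)[O-])c2)oc2cc(OS(=O)(=O)[O-])cc(O)c12.[Na+].[Na+].[Na+].[Na+] | intermediate
17 | quercetin 3,7,3',4'-tetra-O-sulfate, 2-[3,4-bis(sulfooxy)phenyl]-5-hydroxy-4-oxo-4H-chromene-3,7-diyl bis(hydrogen sulfate) | O=c1c(OS(=O)(=O)O)c(-c2ccc(OS(=O)(=O)O)c(OS(=O)(=O)O)c2)oc2cc(OS(=O)(=O)O)cc(O)c12 | target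

## Step count and least certain steps

Total step count: 8. Longest linear sequence: 7 steps (steps 1, 2, 3, 5, 6, 7, 8 from compound 1); the keto ester branch joins at step 5 after one step.

**Step 5 (key step, proposed new method).** The most likely failure is attack of the enolate through carbon, followed by acyl migration (acyl-alkylation) or simple C-arylation, because β-keto ester enolates normally engage arynes at carbon. O-arylation from the wrong enolate geometry, or protonation of the aryl anion before ring closure, would instead stop at an uncyclised aryl enol ether. The fallback uses known chemistry, sets out from 1 and 8 and returns at 14. Compound 1 is C-acylated ortho to the hydroxyl with methoxyacetic acid and BF3·OEt2 (O-acylation, then chelate-directed Fries shift) to 1-(2-hydroxy-4,6-dimethoxyphenyl)-2-methoxyethan-1-one F1. F1 is esterified with 8 (carbodiimide, DMAP) to 2-(2-methoxyacetyl)-3,5-dimethoxyphenyl 3,4-bis(benzyloxy)benzoate F2. Baker–Venkataraman rearrangement (KOt-Bu, THF) gives 1-[3,4-bis(benzyloxy)phenyl]-3-(2-hydroxy-4,6-dimethoxyphenyl)-2-methoxypropane-1,3-dione F3. Acid-catalysed cyclodehydration (TsOH, toluene) gives 3',4'-bis(benzyloxy)-3,5,7-trimethoxyflavone F4, and the BBr3 and pentamethylbenzene conditions of step 6 convert F4 into 14.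

**Step 2.** The most likely failure is metalation at the ring position between the two methoxy groups, or anionic ortho-Fries migration of the carbamoyl group before the silyl chloride is added. The fallback sets out from 1 and returns at 7. Compound 1 is brominated at low temperature (NBS, CH2Cl2, −78 °C) to 2-bromo-3,5-dimethoxyphenol F5, which is separated from its 4-bromo isomer. F5 is O-silylated with hexamethyldisilazane to (2-bromo-3,5-dimethoxyphenoxy)trimethylsilane F6. n-BuLi then effects bromine–lithium exchange and a retro-Brook shift of silicon from oxygen to carbon, and the resulting lithium salt of 6 is triflated with Tf2O to give 7.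

**Step 4.** The most likely failure is self-condensation of the ester enolate, or incomplete acylation because the product quenches enolate by proton transfer. The fallback sets out from 8 through 10 and returns at 11. Compound 10 is acylated onto the magnesium enolate of potassium methyl malonate (MgCl2, Et3N) with decarboxylation, giving methyl 3-[3,4-bis(benzyloxy)phenyl]-3-oxopropanoate F7. Diazo transfer (a sulfonyl azide, Et3N) gives methyl 3-[3,4-bis(benzyloxy)phenyl]-2-diazo-3-oxopropanoate F8. O–H insertion of the rhodium carbenoid into benzyl alcohol, catalysed by dirhodium tetraacetate, Rh2(OAc)4, gives 11.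

**Step 6.** The most likely failure is transfer of benzyl groups to ring A carbons if scavenging is incomplete, together with sluggish cleavage of the 7-methyl ether. The fallback sets out from 13 and returns at 14. The benzyl groups are first removed by hydrogenolysis (H2, Pd/C, THF–MeOH) to 3,3',4'-trihydroxy-5,7-dimethoxyflavone F9, and BBr3 then removes the two methyl ethers with no benzyl cations present.

**Step 7.** The most likely failure is incomplete sulfation at the crowded catechol pair, or slow creep of sulfation onto the chelated 5-hydroxyl under forcing conditions, either of which gives mixtures of anionic products that are hard to separate. The fallback sets out from 14 and returns at 16. Compound 14 is treated with 2,2,2-trichloroethyl chlorosulfate, Et3N and DMAP to give the neutral quercetin 3,7,3',4'-tetrakis(2,2,2-trichloroethyl sulfate) F10, which can be purified on silica away from under- and over-sulfated material. Reductive removal of the trichloroethyl groups (zinc dust, HCO2NH4, MeOH) gives tetraammonium quercetin 3,7,3',4'-tetrasulfate F11, and exchange with NaOAc gives 16.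

**Step 8.** The most likely failure is self-catalysed hydrolysis of sulfate esters while the acidic solution is concentrated. The fallback sets out from 15 and returns at 17. Crude 15 is treated with aqueous Ba(OH)2, which removes triethylamine and precipitates inorganic sulfate, leaving dibarium quercetin 3,7,3',4'-tetrasulfate F12 in solution for gel filtration. Exactly two equivalents of cold H2SO4 then precipitate BaSO4 and leave 17 in the filtrate for immediate freeze-drying.

## Further compounds

F1 | step 5 | 1-(2-hydroxy-4,6-dimethoxyphenyl)-2-methoxyethan-1-one | COCC(=O)c1c(O)cc(OC)cc1OC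
F2 | step 5 | 2-(2-methoxyacetyl)-3,5-dimethoxyphenyl 3,4-bis(benzyloxy)benzoate | COCC(=O)c1c(OC(=O)c2ccc(OCc3ccccc3)c(OCc3ccccc3)c2)cc(OC)cc1OC
F3 | step 5 | 1-[3,4-bis(benzyloxy)phenyl]-3-(2-hydroxy-4,6-dimethoxyphenyl)-2-methoxypropane-1,3-dione (racemic) | COC(C(=O)c1ccc(OCc2ccccc2)c(OCc2ccccc2)c1)C(=O)c1c(O)cc(OC)cc1OC
F4 | step 5 | 3',4'-bis(benzyloxy)-3,5,7-trimethoxyflavone | COc1cc(OC)c2c(=O)c(OC)c(-c3ccc(OCc4ccccc4)c(OCc4ccccc4)c3)oc2c1
F5 | step 2 | 2-bromo-3,5-dimethoxyphenol | COc1cc(O)c(Br)c(OC)c1
F6 | step 2 | (2-bromo-3,5-dimethoxyphenoxy)trimethylsilane | COc1cc(O[Si](C)(C)C)c(Br)c(OC)c1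
F7 | step 4 | methyl 3-[3,4-bis(benzyloxy)phenyl]-3-oxopropanoate | COC(=O)CC(=O)c1ccc(OCc2ccccc2)c(OCc2ccccc2)c1
F8 | step 4 | methyl 3-[3,4-bis(benzyloxy)phenyl]-2-diazo-3-oxopropanoate | COC(=O)C(=[N+]=[N-])C(=O)c1ccc(OCc2ccccc2)c(OCc2ccccc2)c1
F9 | step 6 | 3,3',4'-trihydroxy-5,7-dimethoxyflavone | COc1cc(OC)c2c(=O)c(O)c(-c3ccc(O)c(O)c3)oc2c1
F10 | step 7 | quercetin 3,7,3',4'-tetrakis(2,2,2-trichloroethyl sulfate) | O=c1c(OS(=O)(=O)OCC(Cl)(Cl)Cl)c(-c2ccc(OS(=O)(=O)OCC(Cl)(Cl)Cl)c(OS(=O)(=O)OCC(Cl)(Cl)Cl)c2)oc2cc(OS(=O)(=O)OCC(Cl)(Cl)Cl)cc(O)c12
F11 | step 7 | tetraammonium quercetin 3,7,3',4'-tetrasulfate | O=c1c(OS(=O)(=O)[O-])c(-c2ccc(OS(=O)(=O)[O-])c(OS(=O)(=O)[O-])c2)oc2cc(OS(=O)(=O)[O-])cc(O)c12.[NH4+].[NH4+].[NH4+].[NH4+]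
F12 | step 8 | dibarium quercetin 3,7,3',4'-tetrasulfate | O=c1c(OS(=O)(=O)[O-])c(-c2ccc(OS(=O)(=O)[O-])c(OS(=O)(=O)[O-])c2)oc2cc(OS(=O)(=O)[O-])cc(O)c12.[Ba+2].[Ba+2]
A1 | alternative 1 | methyl (Z)-8-(benzyloxy)-9-[3,4-bis(benzyloxy)phenyl]-3,5,7-trioxonon-8-enoate | COC(=O)CC(=O)CC(=O)CC(=O)/C(OCc1ccccc1)=C/c1ccc(OCc2ccccc2)c(OCc2ccccc2)c1
A2 | alternative 1 | (Z)-2-(benzyloxy)-3-[3,4-bis(benzyloxy)phenyl]-1-(2,4,6-trihydroxyphenyl)prop-2-en-1-one | O=C(/C(OCc1ccccc1)=C/c1ccc(OCc2ccccc2)c(OCc2ccccc2)c1)c1c(O)cc(O)cc1O
A3 | alternative 2 | 2,4-bis(benzyloxy)-6-{[3,4-bis(benzyloxy)benzoyl]oxy}benzoyl chloride | O=C(Cl)c1c(OCc2ccccc2)cc(OCc2ccccc2)cc1OC(=O)c1ccc(OCc2ccccc2)c(OCc2ccccc2)c1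
A4 | alternative 2 | (benzyloxymethylene)triphenylphosphorane | C(OCc1ccccc1)=P(c1ccccc1)(c1ccccc1)c1ccccc1
A5 | alternative 2 | 3,5,7,3',4'-penta-O-benzylquercetin | O=c1c(OCc2ccccc2)c(-c2ccc(OCc3ccccc3)c(OCc3ccccc3)c2)oc2cc(OCc3ccccc3)cc(OCc3ccccc3)c12
A6 | alternative 3 | phloroglucinol | Oc1cc(O)cc(O)c1
A7 | alternative 3 | methyl 3-(3,4-dimethoxyphenyl)-2-methoxy-3-oxopropanoate (racemic) | COC(=O)C(OC)C(=O)c1ccc(OC)c(OC)c1
A8 | alternative 3 | 5,7-dihydroxy-3,3',4'-trimethoxyflavone | COc1ccc(-c2oc3cc(O)cc(O)c3c(=O)c2OC)cc1OC
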